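**Retrosynthetic overview**

1. Ring numbering (cyclohexenone of the target): C1 = ketone, C2 = heptenyl-bearing alkene carbon, C3 = CH2OH-bearing alkene carbon, C4 = carbinol, C5 = oxirane CH, C6 = quaternary oxirane carbon. Last disconnections: C2–heptenyl (Stille at a C2–Br) and the enoic acid chain (cross-metathesis, then oxidation, of a C6 allyl group).
2. Key disconnection: C2 is taken out of the ring as a CBr unit. The 2-bromocyclohex-2-enone arises by one-carbon ring expansion of a cyclopentane (C1, C3, C4, C5, C6): dibromocarbene adds to its C1=C3 silyl enol ether and the dibromocyclopropane opens across the old C1–C3 bond.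
3. Enabling feature: in the six-membered ring C2 lies between the carbonyl C1 and C3 and carries only a substituent that cross-coupling can deliver, and C6 is a fully substituted oxirane carbon, so the five-membered ketone can enolise only towards C3 and the insertion site is unambiguous.
4. Stereochemistry is settled on the five-membered ring: C4 comes from (R)-4-silyloxycyclopent-2-enone, and C5/C6 from a hydroxyl-directed epoxidation (all-cis), which gives the syn C4–O/oxirane relation. The ring expansion touches none of these centres.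
5. Order of ring formation: cyclopentene (purchased) → oxirane → transient dibromocyclopropane → cyclohexenone.

Key step: step 9

Remark: TBS = tert-butyldimethylsilyl, TMS = trimethylsilyl, allyl = prop-2-en-1-yl. The C3 centre of 8 and 9 and the two cyclopropane centres of 11 are transient (they become sp2), so the expected isomer is drawn for 8 and 9 and the centres of 11 are left open. Compound 1, allyltributylstannane, methacrolein, hept-1-yne and tributyltin hydride are taken as commercial.

**Route**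

Step 1
Reactants: 1 (R)-4-(TBS-oxy)cyclopent-2-en-1-one
Product: 2 (R)-4-(TBS-oxy)-2-iodocyclopent-2-en-1-one
Conditions: I2, pyridine/CH2Cl2, 0 °C → rt
Reagents that add atoms: iodine, II
Why: Iodine–pyridine α-iodination of a cyclic enone (conjugate addition of pyridine, iodination of the enolate, elimination; a Baylis–Hillman-like manifold) is established for 4-silyloxycyclopentenones and does not touch the C4 stereocentre.

Step 2
Reactants: 2 (R)-4-(TBS-oxy)-2-iodocyclopent-2-en-1-one
Product: 3 (R)-2-allyl-4-(TBS-oxy)cyclopent-2-en-1-one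
Conditions: allylSnBu3, Pd2(dba)3 (cat.), AsPh3, CuI, NMP, rt
Reagents that add atoms: allyltributylstannane, C=CC[Sn](CCCC)(CCCC)CCCC
Why: Stille coupling of the α-iodoenone runs under neutral conditions at room temperature, so the base-labile β-silyloxy ketone survives and the allyl double bond should not migrate into conjugation.

Step 3
Reactants: 3 (R)-2-allyl-4-(TBS-oxy)cyclopent-2-en-1-one
Product: 4 (1S,4R)-2-allyl-4-(TBS-oxy)cyclopent-2-en-1-ol (1,4-cis)
Conditions: NaBH4, CeCl3·7H2O, MeOH, −78 °C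
Reagents that add atoms: none
Why: Luche 1,2-reduction; hydride should attack the carbonyl from the face opposite the C4 silyloxy group, so the new carbinol centre (1S) is cis to OTBS.

Step 4
Reactants: 4 (1S,4R)-2-allyl-4-(TBS-oxy)cyclopent-2-en-1-ol
Product: 5 (1S,2S,4R,5R)-1-allyl-4-(TBS-oxy)-6-oxabicyclo[3.1.0]hexan-2-ol (oxirane, OH and OTBS all cis)
Conditions: VO(acac)2 (cat.), t-BuOOH (in decane), CH2Cl2, 0 °C → rt
Reagents that add atoms: tert-butyl hydroperoxide, CC(C)(C)OO
Why: Vanadium-catalysed hydroxyl-directed epoxidation of the cyclic allylic alcohol delivers oxygen to the trisubstituted ring alkene on the face of the C1 hydroxyl, which sets C5 and C6 with the oxirane cis to OH and therefore cis to the C4 silyloxy group, while the remote monosubstituted allyl alkene is neither directed nor reactive enough.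

Step 5
Reactants: 5 (1S,2S,4R,5R)-1-allyl-4-(TBS-oxy)-6-oxabicyclo[3.1.0]hexan-2-ol
Product: 6 (1R,4R,5R)-1-allyl-4-(TBS-oxy)-6-oxabicyclo[3.1.0]hexan-2-one
Conditions: Dess–Martin periodinane, CH2Cl2, rt
Reagents that add atoms: none
Why: Dess–Martin oxidation removes the temporary directing carbinol under near-neutral conditions that leave the oxirane, the silyl ether and the quaternary, non-epimerisable C6 centre intact.

Step 6
Reactants: 6 (1R,4R,5R)-1-allyl-4-(TBS-oxy)-6-oxabicyclo[3.1.0]hexan-2-one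
Product: 8 (1R,3R,4R,5R)-1-allyl-4-(TBS-oxy)-3-(hydroxymethyl)-6-oxabicyclo[3.1.0]hexan-2-one, via lithium enolate 7 (not isolated)
Conditions: LiHMDS, THF, −78 °C; CH2O (gas, from cracked paraformaldehyde), −78 °C; aq. NH4Cl
Reagents that add atoms: formaldehyde, C=O
Why: Because C6 is a quaternary oxirane carbon the ketone can be deprotonated only at C3, and the kinetic lithium enolate should undergo the aldol addition to monomeric formaldehyde at −78 °C faster than it expels the β-silyloxy group; the new C3 centre (expected trans to OTBS) is erased in step 8.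

Step 7
Reactants: 8 (1R,3R,4R,5R)-1-allyl-4-(TBS-oxy)-3-(hydroxymethyl)-6-oxabicyclo[3.1.0]hexan-2-one
Product: 9 (1R,3R,4R,5R)-1-allyl-4-(TBS-oxy)-3-[(TBS-oxy)methyl]-6-oxabicyclo[3.1.0]hexan-2-one
Conditions: TBSCl, imidazole, DMF, 0 °C
Reagents that add atoms: tert-butyldimethylsilyl chloride, CC(C)(C)[Si](C)(C)Cl
Why: Imidazole-mediated silylation of the primary alcohol is mild enough to avoid retro-aldol loss of formaldehyde from the β-hydroxy ketone.

Step 8
Reactants: 9 (1R,3R,4R,5R)-1-allyl-4-(TBS-oxy)-3-[(TBS-oxy)methyl]-6-oxabicyclo[3.1.0]hexan-2-one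
Product: 10 (1R,4R,5R)-1-allyl-4-(TBS-oxy)-3-[(TBS-oxy)methyl]-2-(TMS-oxy)-6-oxabicyclo[3.1.0]hex-2-ene
Conditions: TMSOTf, Et3N, CH2Cl2, −20 → 0 °C
Reagents that add atoms: trimethylsilyl trifluoromethanesulfonate, C[Si](C)(C)OS(=O)(=O)C(F)(F)F
Why: Soft enolisation with silyl triflate and amine (no free enolate, hence no β-elimination of either silyloxy group) should give the only possible, fully substituted C1=C3 silyl enol ether.

Step 9
Reactants: 10 (1R,4R,5R)-1-allyl-4-(TBS-oxy)-3-[(TBS-oxy)methyl]-2-(TMS-oxy)-6-oxabicyclo[3.1.0]hex-2-ene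
Product: 12 (1R,5R,6R)-1-allyl-3-bromo-5-(TBS-oxy)-4-[(TBS-oxy)methyl]-7-oxabicyclo[4.1.0]hept-3-en-2-one, via dibromocyclopropane adduct 11 (not isolated)
Conditions: CHBr3 (in excess over base), KOtBu, pentane, −30 °C → rt
Reagents that add atoms: bromoform, BrC(Br)Br
Why: Dibromocarbene (α-elimination of bromoform) adds as an electrophile to the electron-rich, fully substituted silyl enol ether C1=C3 in a concerted cheletropic [2+1] closure of the three-membered ring, giving the 1-siloxy-6,6-dibromobicyclo[3.1.0]hexane 11. On warming, ring strain and the oxygen lone pair at C1 drive disrotatory electrocyclic opening of the cyclopropane with loss of the endo bromide (Woodward–Hoffmann–DePuy rule); this cleaves the old C1–C3 bond, so the five-membered ring becomes the six-membered ring with the carbene carbon inserted as C2, and bromide then removes the TMS group from the 2-bromo-oxyallyl cation to leave the C1 ketone and the C2(Br)=C3 double bond. The closest known reaction type is the dihalocarbene one-carbon ring expansion of cycloalkanone silyl enol ethers to 2-halocycloalk-2-enones. No stereocentre of the product is formed: the two cyclopropane centres are transient, C4, C5 and C6 are untouched, and either face of attack converges because both carbene substituents are bromine, so one is always endo. The step needs chemoselectivity over the allyl group, secured by the much higher nucleophilicity of the tetrasubstituted enol ether towards the carbene, and regioselectivity of insertion, secured because the quaternary C6 allowed the enol ether to form only towards C3. Bromoform in excess over tert-butoxide leaves no base to attack the bromoenone, which also arrives with the C2 halogen that direct α-halogenation of so hindered an enone would have to force.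

Step 10
Reactants: 12 (1R,5R,6R)-1-allyl-3-bromo-5-(TBS-oxy)-4-[(TBS-oxy)methyl]-7-oxabicyclo[4.1.0]hept-3-en-2-one
Product: 13 (E)-4-[(1R,5R,6R)-3-bromo-5-(TBS-oxy)-4-[(TBS-oxy)methyl]-2-oxo-7-oxabicyclo[4.1.0]hept-3-en-1-yl]-2-methylbut-2-enal
Conditions: methacrolein (excess), Grubbs second-generation catalyst (cat.), CH2Cl2, 40 °C
Reagents that add atoms: methacrolein, CC(=C)C=O
Why: Olefin cross-metathesis of the terminal allyl group with excess methacrolein should give the trisubstituted (E)-enal under thermodynamic control, the tetrasubstituted electron-poor bromoalkene being inert to the ruthenium carbene.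

Step 11
Reactants: 14 hept-1-yne
Product: 15 (E)-tributyl(hept-1-en-1-yl)stannane
Conditions: Bu3SnH, AIBN (cat.), neat, 90 °C
Reagents that add atoms: tributyltin hydride, CCCC[SnH](CCCC)CCCC
Why: Radical hydrostannation of a terminal alkyne places tin at the terminal carbon, and reversible stannyl-radical addition equilibrates the product towards the (E)-alkenylstannane.

Step 12
Reactants: 13 (E)-4-[(1R,5R,6R)-3-bromo-5-(TBS-oxy)-4-[(TBS-oxy)methyl]-2-oxo-7-oxabicyclo[4.1.0]hept-3-en-1-yl]-2-methylbut-2-enal; 15 (E)-tributyl(hept-1-en-1-yl)stannane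
Product: 16 (E)-4-[(1R,5R,6R)-5-(TBS-oxy)-4-[(TBS-oxy)methyl]-3-[(E)-hept-1-en-1-yl]-2-oxo-7-oxabicyclo[4.1.0]hept-3-en-1-yl]-2-methylbut-2-enal
Conditions: Pd2(dba)3 (cat.), AsPh3, toluene, 100 °C
Reagents that add atoms: none
Why: Stille coupling of the α-bromoenone with the alkenylstannane proceeds with retention of alkene geometry under neutral conditions that tolerate the oxirane, the enal and both silyl ethers.

Step 13
Reactants: 16 (E)-4-[(1R,5R,6R)-5-(TBS-oxy)-4-[(TBS-oxy)methyl]-3-[(E)-hept-1-en-1-yl]-2-oxo-7-oxabicyclo[4.1.0]hept-3-en-1-yl]-2-methylbut-2-enal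
Product: 17 (E)-4-[(1R,5R,6R)-5-(TBS-oxy)-4-[(TBS-oxy)methyl]-3-[(E)-hept-1-en-1-yl]-2-oxo-7-oxabicyclo[4.1.0]hept-3-en-1-yl]-2-methylbut-2-enoic acid
Conditions: NaClO2, NaH2PO4, 2-methyl-2-butene, t-BuOH/H2O, 0 °C → rt
Reagents that add atoms: sodium chlorite, [Na+].[O-]Cl=O
Why: Pinnick (chlorite) oxidation converts the enal into the enoic acid chemoselectively, with 2-methyl-2-butene scavenging hypochlorous acid before it can attack the diene.

Step 14
Reactants: 17 (E)-4-[(1R,5R,6R)-5-(TBS-oxy)-4-[(TBS-oxy)methyl]-3-[(E)-hept-1-en-1-yl]-2-oxo-7-oxabicyclo[4.1.0]hept-3-en-1-yl]-2-methylbut-2-enoic acid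
Product: 18 (2E)-4-[(1R,5R,6R)-3-[(1E)-hept-1-en-1-yl]-5-hydroxy-4-(hydroxymethyl)-2-oxo-7-oxabicyclo[4.1.0]hept-3-en-1-yl]-2-methylbut-2-enoic acid (CNP0332048.1, the target)
Conditions: 48% aq. HF, MeCN, 0 °C → rt
Reagents that add atoms: none
Why: Acidic fluoride cleaves both silyl ethers without exposing the base-sensitive epoxy-enone to alkoxide or basic fluoride, and no stereocentre is affected.

**Compound list**

1 | (R)-4-(TBS-oxy)cyclopent-2-en-1-one | C1[C@@H](O[Si](C)(C)C(C)(C)C)C=CC1=O | starting material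
2 | (R)-4-(TBS-oxy)-2-iodocyclopent-2-en-1-one | C1[C@@H](O[Si](C)(C)C(C)(C)C)C=C(I)C1=O | intermediate
3 | (R)-2-allyl-4-(TBS-oxy)cyclopent-2-en-1-one | C1[C@@H](O[Si](C)(C)C(C)(C)C)C=C(CC=C)C1=O | intermediate
4 | (1S,4R)-2-allyl-4-(TBS-oxy)cyclopent-2-en-1-ol (cis) | C1[C@@H](O[Si](C)(C)C(C)(C)C)C=C(CC=C)[C@H]1O | intermediate
5 | (1S,2S,4R,5R)-1-allyl-4-(TBS-oxy)-6-oxabicyclo[3.1.0]hexan-2-ol (all-cis) | C1[C@@H](O[Si](C)(C)C(C)(C)C)[C@H]2O[C@@]2(CC=C)[C@H]1O | intermediate
6 | (1R,4R,5R)-1-allyl-4-(TBS-oxy)-6-oxabicyclo[3.1.0]hexan-2-one | C1[C@@H](O[Si](C)(C)C(C)(C)C)[C@H]2O[C@@]2(CC=C)C1=O | intermediate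
7 | lithium enolate of 6 (lithium (1R,4R,5R)-1-allyl-4-(TBS-oxy)-6-oxabicyclo[3.1.0]hex-2-en-2-olate) | [Li+].[O-]C1=C[C@@H](O[Si](C)(C)C(C)(C)C)[C@H]2O[C@@]12CC=C | intermediate
8 | (1R,3R,4R,5R)-1-allyl-4-(TBS-oxy)-3-(hydroxymethyl)-6-oxabicyclo[3.1.0]hexan-2-one | [C@@H]1(CO)[C@@H](O[Si](C)(C)C(C)(C)C)[C@H]2O[C@@]2(CC=C)C1=O | intermediate
9 | (1R,3R,4R,5R)-1-allyl-4-(TBS-oxy)-3-[(TBS-oxy)methyl]-6-oxabicyclo[3.1.0]hexan-2-one | [C@@H]1(CO[Si](C)(C)C(C)(C)C)[C@@H](O[Si](C)(C)C(C)(C)C)[C@H]2O[C@@]2(CC=C)C1=O | intermediate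
10 | (1R,4R,5R)-1-allyl-4-(TBS-oxy)-3-[(TBS-oxy)methyl]-2-(TMS-oxy)-6-oxabicyclo[3.1.0]hex-2-ene | C[Si](C)(C)OC1=C(CO[Si](C)(C)C(C)(C)C)[C@@H](O[Si](C)(C)C(C)(C)C)[C@H]2O[C@@]12CC=C | intermediate
11 | dibromocyclopropane adduct of 10 (6,6-dibromo-1-(TMS-oxy)bicyclo[3.1.0]hexane core fused to the oxirane; the two cyclopropane ring-fusion carbons of open configuration) | C[Si](C)(C)OC12C(Br)(Br)C1(CO[Si](C)(C)C(C)(C)C)[C@@H](O[Si](C)(C)C(C)(C)C)[C@H]3O[C@@]23CC=C | intermediate
12 | (1R,5R,6R)-1-allyl-3-bromo-5-(TBS-oxy)-4-[(TBS-oxy)methyl]-7-oxabicyclo[4.1.0]hept-3-en-2-one | BrC1=C(CO[Si](C)(C)C(C)(C)C)[C@@H](O[Si](C)(C)C(C)(C)C)[C@H]2O[C@@]2(CC=C)C1=O | intermediate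
13 | (E)-4-[(1R,5R,6R)-3-bromo-5-(TBS-oxy)-4-[(TBS-oxy)methyl]-2-oxo-7-oxabicyclo[4.1.0]hept-3-en-1-yl]-2-methylbut-2-enal | BrC1=C(CO[Si](C)(C)C(C)(C)C)[C@@H](O[Si](C)(C)C(C)(C)C)[C@H]2O[C@@]2(C/C=C(\C)C=O)C1=O | intermediate
14 | hept-1-yne | CCCCCC#C | starting material
15 | (E)-tributyl(hept-1-en-1-yl)stannane | CCCCC/C=C/[Sn](CCCC)(CCCC)CCCC | intermediate
16 | (E)-4-[(1R,5R,6R)-5-(TBS-oxy)-4-[(TBS-oxy)methyl]-3-[(E)-hept-1-en-1-yl]-2-oxo-7-oxabicyclo[4.1.0]hept-3-en-1-yl]-2-methylbut-2-enal | CCCCC/C=C/C1=C(CO[Si](C)(C)C(C)(C)C)[C@@H](O[Si](C)(C)C(C)(C)C)[C@H]2O[C@@]2(C/C=C(\C)C=O)C1=O | intermediate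
17 | (E)-4-[(1R,5R,6R)-5-(TBS-oxy)-4-[(TBS-oxy)methyl]-3-[(E)-hept-1-en-1-yl]-2-oxo-7-oxabicyclo[4.1.0]hept-3-en-1-yl]-2-methylbut-2-enoic acid | CCCCC/C=C/C1=C(CO[Si](C)(C)C(C)(C)C)[C@@H](O[Si](C)(C)C(C)(C)C)[C@H]2O[C@@]2(C/C=C(\C)C(=O)O)C1=O | intermediate
18 | (2E)-4-[(1R,5R,6R)-3-[(1E)-hept-1-en-1-yl]-5-hydroxy-4-(hydroxymethyl)-2-oxo-7-oxabicyclo[4.1.0]hept-3-en-1-yl]-2-methylbut-2-enoic acid (CNP0332048.1) | CCCCC/C=C/C1=C(CO)[C@@H](O)[C@H]2O[C@@]2(C/C=C(\C)C(=O)O)C1=O | target

**Step count and risks**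

Total step count: 14. Longest linear sequence: 13 steps (1 to 18 through steps 1–10 and 12–14); step 11 is a one-step side branch.

Steps most likely to fail:

Step 9. The process at risk is tert-butoxide attack on the oxirane or on the bromoenone as it forms, together with slow carbene addition to the crowded enol ether and competing cyclopropanation of the allyl group. The fallback replaces the carbene/electrocyclic route by an oxidative radical ring enlargement and sets out from 10. A Simmons–Smith cyclopropanation (Et2Zn, CH2I2, CH2Cl2, 0 °C) should give the siloxycyclopropane F1. Opening of its internal cyclopropane bond with FeCl3 in DMF (Ito–Saegusa-type ring enlargement through a β-keto radical) should give the six-membered β-chloro ketone F2. α-Bromination at C2, the only enolisable position, with phenyltrimethylammonium tribromide in THF (a reagent that spares isolated alkenes) should give the 2-bromo-3-chloro ketone F3, and triethylamine-induced loss of HCl returns to the route at 12.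

Step 6. The process at risk is E1cB expulsion of the C4 silyloxy group from the lithium enolate, with retro-aldol loss or double addition of formaldehyde as further losses. The fallback avoids the free enolate and sets out from 6. Soft enolisation (TMSOTf, Et3N, CH2Cl2, 0 °C) should give the trimethylsilyl enol ether F4, and a lanthanide-triflate-catalysed aqueous Mukaiyama aldol with formalin (Yb(OTf)3, THF/H2O, rt) should hydroxymethylate C3 and return to the route at 8.

Step 4. The process at risk is erosion of facial selectivity, because the cis silyloxy group at C4 shields the very face to which the hydroxyl directs. The fallback sets the oxirane on the enone by hydrogen-bond-directed nucleophilic epoxidation and sets out from 3, bypassing steps 3–5. Desilylation (HF·pyridine, THF) should give the hydroxy enone (R)-2-allyl-4-hydroxycyclopent-2-en-1-one F5. Weitz–Scheffer epoxidation directed by the free C4 hydroxyl (t-BuOOH, Triton B, THF, 0 °C) should give the syn epoxy alcohol (1R,4R,5R)-1-allyl-4-hydroxy-6-oxabicyclo[3.1.0]hexan-2-one F6, and silylation (TBSCl, imidazole, DMF) returns to the route at 6.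

Further compounds
F1 | step 9 | siloxycyclopropane from 10 (1-(TMS-oxy)bicyclo[3.1.0]hexane core fused to the oxirane; cyclopropane ring-fusion carbons of open configuration) | C[Si](C)(C)OC12CC1(CO[Si](C)(C)C(C)(C)C)[C@@H](O[Si](C)(C)C(C)(C)C)[C@H]3O[C@@]23CC=C
F2 | step 9 | (1R,5S,6R)-1-allyl-4-chloro-5-(TBS-oxy)-4-[(TBS-oxy)methyl]-7-oxabicyclo[4.1.0]heptan-2-one (C4 of the bicycle open) | O=C1CC(Cl)(CO[Si](C)(C)C(C)(C)C)[C@@H](O[Si](C)(C)C(C)(C)C)[C@H]2O[C@@]12CC=C
F3 | step 9 | (1R,5S,6R)-1-allyl-3-bromo-4-chloro-5-(TBS-oxy)-4-[(TBS-oxy)methyl]-7-oxabicyclo[4.1.0]heptan-2-one (C3 and C4 of the bicycle open) | O=C1C(Br)C(Cl)(CO[Si](C)(C)C(C)(C)C)[C@@H](O[Si](C)(C)C(C)(C)C)[C@H]2O[C@@]12CC=C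
F4 | step 6 | (1R,4R,5R)-1-allyl-4-(TBS-oxy)-2-(TMS-oxy)-6-oxabicyclo[3.1.0]hex-2-ene | C[Si](C)(C)OC1=C[C@@H](O[Si](C)(C)C(C)(C)C)[C@H]2O[C@@]12CC=C
F5 | step 4 | (R)-2-allyl-4-hydroxycyclopent-2-en-1-one | C1[C@@H](O)C=C(CC=C)C1=O
F6 | step 4 | (1R,4R,5R)-1-allyl-4-hydroxy-6-oxabicyclo[3.1.0]hexan-2-one | C1[C@@H](O)[C@H]2O[C@@]2(CC=C)C1=O
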